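I count spare partner.

| flask | substrate | partner | remark | time |
|---|---|---|---|---|
| dusk | 0.60 M | 0.60 M | run made earlier |  |
| midnight | 0.20 M | 0.60 M | run made earlier |  |
| delta | 0.40 M | 0.600 M |  | 2.0 min |
| zeta | 0.40 M | 0.780 M |  | 2.0 min |

| run | time / s | single product / % | substrate / % | bis adduct / % |
|---|---|---|---|---|
| dusk | 10.0 | 56 | 42 | 2 |
| dusk | 12.0 | 57 | 41 | 1 |
| dusk | 25.0 | 75 | 25 | 0 |
| midnight | 10.0 | 65 | 30 | 2 |
| midnight | 15.0 | 78 | 18 | 1 |
| midnight | 20.0 | 89 | 12 | 2 |
| midnight | 25.0 | 88 | 5 | 4 |

(standard deviation of a reading: 2 percentage points)



- which of these there is most of at the end, counted by the substrate in it, delta (single product / substrate / bis adduct)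
- which of these there is most of at the end, counted by the substrate in it, zeta (single product / substrate / bis adduct)
- the largest of these amounts at the end, in percent of the substrate charged, delta
- the largest of these amounts at the end, in percent of the substrate charged, zeta

The readings show substrate and partner making single product, and partner then turning single product into bis adduct. Delta has 0.200 M of spare partner, the partner charge minus the substrate charge, and zeta has 0.380 M, so substrate is the limiting reagent in both. Midnight's substrate is down to 5 % by 25.0 s, and delta and zeta get 2.0 min, which is longer, so I expect single product on top.

What it loses is the leak, the share carried on to bis adduct, which I scale with spare partner and with time. Midnight has 0.400 M spare, and its last two bis adduct readings average 3.00 % at about 22.5 s. Each reading is good to 2 percentage points, so this is rough. Scaled up, the leak is 8.00 % in delta and 15.2 % in zeta, which leaves single product at 92.3 % and 85.9 %.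

The forecast, “Single product therefore dominates”, gives 92 % in delta and 87 % in zeta, and its zeta figure stands above mine.

The flasks give single product at 92.9 % in delta and single product at 88.4 % in zeta.

    substrate + partner → single product + by-product (k = 0.230 M⁻¹ s⁻¹)
    partner + single product → bis adduct + by-product (k = 0.00380 M⁻¹ s⁻¹)
    partner → decomposed reagent (k = 0.00240 s⁻¹)
    partner ⇌ dormant form (K = 0.520, k = 0.00130 s⁻¹)

Spare partner does not stand still: delta ends with 0.101 M free against 0.200 M spare. The same run without that wearing away gives single product 77.3 % instead of 92.9 %, the largest single effect. Zeta recharged with 0.20 M of partner has −0.200 M spare, so its charge leaves 50.0 % of the substrate without partner, and that flask ends with substrate on top at 52.7 %.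

The data come from a simulation with made-up constants, and the scatter is random.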